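# Synthesis proposal for CNP0249520.1, an 8-angeloyloxy-1,3,10-trihydroxy germacra-4,11(13)-dien-12,6-olide

Skeletal atoms carry germacrane numbers throughout: C1–C10 form the ring, C11 is the lactone α-carbon, C12 the lactone carbonyl, C13 the exocyclic methylene carbon, C14 the methyl on C10 and C15 the methyl on C4.

## The problem

The target is a ten-membered carbocycle (C1–C10) trans-fused at C6–C7 to an α-methylene-γ-butyrolactone. It carries a Z trisubstituted C4=C5 alkene in which C3 and C6 are cis, free hydroxyls at C1, C3 and C10 (tertiary), and an angelate at C8. Its configuration is 1S,3S,6S,7S,8R,10R.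

The stereocentres fall into three groups. C6, C7 and C8 are contiguous on the lactone side. C10 and C1 are a vicinal diol across the ring. C3 is cut off from the rest by the alkene and has to be set by a reagent. Within the groups, C6 can direct C7 through the five-membered ring, C10 can direct C8 (1,3) and C1 (1,2), and nothing directs C10 itself except the conformation of the closing ring.

Several groups will not bear rough handling. The α-methylene lactone is a Michael acceptor and a radical acceptor. The angelate drifts to the tiglate with acid, base or heat. The C3–O and C6–O bonds are allylic. A ketone at C8 would sit β to the C6 acyloxy group and α to the ring-fusion hydrogen at C7.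

The medium ring adds the usual entropic and transannular cost of closure. The feature that opens the structure is that the lactone carbons C7 and C11 each carry exactly one exocyclic carbon, C8 and C13. A butenolide substituted at C6 can therefore accept C8 as an acyl anion equivalent at C7 and C13 as an iminium carbon at C11 in one conjugate-addition and enolate-trapping operation. C8 then sits at the ketone oxidation level, and C1 and C10 remain as two carbonyl termini for a reductive closure of the ring.

## Retrosynthesis

**Target 30 to amine 27.** The silyl ethers at C1 and C3 of 29 are removed last. The C11=C13 alkene of 29 is traced to the C13 dimethylamino compound 27 by quaternisation and elimination via salt 28. No bond of the skeleton is cut. Carrying C13 as an amine is preferred to a late methylenation of a saturated lactone, which would need a strong base on a molecule holding an angelate and a tertiary alcohol. It also keeps the Michael acceptor out of the reductive steps.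

**Amine 27 to alcohol 24 and angelic acid 25.** The C8–O acyl bond is cut. The ester is put on late, through mixed anhydride 26, so that it meets neither SmI2 nor a hydride. The cut is clean only because C8–OH is the single acylable hydroxyl in 24: C1 is silylated, C3 is silylated, and C10 is tertiary.

**Alcohol 24 to ketone 23, dithiane 22 and diol 21.** C8 is taken back to a ketone and then to its dithiane. Reducing the C8 ketone in the ring, with the C10 hydroxyl 1,3 to it, offers an internal hydride delivery that gives the 8,10-anti diol the target requires. Reducing it in the open chain would set C8 between two similar branches at C7 with no control element. Keeping the dithiane until after ring closure also means that C8 and C10 never coexist as a 1,3-diketone. The C1 hydroxyl is capped (22) before the dithiane is opened, so the forward sequence asks for one selective silylation, one hydrolysis and one directed reduction.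

**Diol 21 to keto aldehyde 20.** The C1–C10 bond is cut. It is the only ring bond flanked by two oxygen-bearing carbons, so a reductive carbonyl coupling returns both hydroxyls and the ring at once. It is also the bond between the termini of the two fragments that the key step joins. Closures at C2–C3 or C9–C10 would need enolate chemistry next to the lactone, and a metathesis at C4=C5 would leave the geometry of a trisubstituted ring alkene open. The precursor is acyclic apart from the lactone. The forward step must close a ten-membered ring and set C1 and C10, which is the least controlled event of the plan.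

**Keto aldehyde 20 to key product 18.** Swern oxidation of alcohol 19 and acid unmasking of the primary silyl ether and the dioxolane of 18 are functional-group changes only. A silyl ether at C1 is chosen over a p-methoxybenzyl ether because oxidative debenzylation would not spare the dithiane and the tertiary amine.

**Key product 18 to butenolide 10, dithiane 14 and iminium salt 15.** The C7–C8 and C11–C13 bonds are cut together. The alternative of alkylating a saturated lactone twice would give up the control of C7 by C6 and use two enolate steps. The butenolide gives the enolate for the second bond as a consequence of the first (via 16 and 17). The precursors are a C10 butenolide, a C4 dithiane and a C1 salt. The forward step must add 1,4, anti to the C6 substituent, without deprotonating C6.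

**Butenolide 10 to enal 7 and methyl propiolate 2.** The C6–C7 bond is cut. A γ-hydroxy ynoate 8 reduces over a poisoned palladium catalyst to the Z enoate 9, which closes to the lactone. C6 is set in the C–C bond-forming step by a catalytic asymmetric alkynylation of an enal. An acrylate ring-closing metathesis of a dienyl carbinol would also give 10, but it costs one more step and needs an enantioselective vinyl addition.

**Enal 7 to aldehyde 1 and methyl propiolate 2.** The C15–C4 bond and the C3–C4 bond are cut. Enal 7 comes from enoate 5 through alcohol 6. Syn carbocupration of ynoate 4 with a methyl cuprate fixes the alkene geometry stereospecifically, with C15 trans to the ester carbon that becomes C6. Ynoate 4 is the silyl ether of 3, made by a first asymmetric alkynylation of the commercial aldehyde 1. A Wittig-type olefination of a methyl ketone would not give this geometry reliably.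

**Dithiane 14 to ketone 13, acetal 11 and dithiol 12.** The two C–S bonds and the ketal C–O bonds are cut. The commercial acetal ketone 11 gives the dithiane at the aldehyde carbon, and the ketone is then masked so that the C8 hydrogen is the only acidic one.

## Roads not taken

**Alternative 1:** The cut removes the two allylic C–O bonds at C3 and C6 together and leads back to ring diene A2, a ten-membered ring with cis C3=C4 and cis C5=C6 bonds, the C1/C10 diol as acetonide, the C8 angelate and an acrylate on C7. In the forward step sensitised singlet oxygen adds across C3 and C6 to give endoperoxide A1. Reduction of the O–O bond and lactonisation of the C6 hydroxyl onto the acrylate follow.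

- Merits: the Z geometry of C4=C5 is automatic because it is the ring alkene of the dioxene. Both oxygens arrive in one suprafacial step with no protecting groups at C3 or C6.
- Weak points: A2 is itself a ten-membered ring, now with a cis,cis-1,3-diene that must reach a near-planar s-cis conformation, and its construction is left open. The ene reaction of singlet oxygen at the trisubstituted C3=C4 bond (allylic hydrogens at C15 and C2) competes with the cycloaddition. Only one face of the diene gives the trans lactone. The peroxide must be reduced without touching the acrylate and the angelate.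
- Comparison: this road is better for the C3–C6 segment. It sets two C–O bonds and the alkene in one step, where the chosen plan spends steps 1 to 7. Against that, the chosen plan sets C3 and C6 by reagent control independent of any ring conformation, fixes the alkene by a stereospecific carbocupration, and does not depend on a medium ring whose synthesis is unsolved.

**Alternative 2:** The cut is made at C2–C3 while a C5–C10 bond is drawn, so the ring contracts to cyclohexanol A4. A4 carries a vinyl group and the hydroxyl on C10 and a 2-(methoxymethoxy)-1-methylvinyl group on C5. In the forward step KH with 18-crown-6 triggers an anionic oxy-Cope rearrangement to cyclodecenone A3.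

- Merits: the ring is made by expansion, with no high dilution and no entropic penalty. C6, C7 and C8 are set on a cyclohexane, where an all-equatorial arrangement is easy to reach. The rearrangement delivers a regiodefined C1=C10 enolate that could be oxidised in the same flask to place the C1 oxygen.
- Weak points: a chair transition state from the trans-diequatorial dialkenyl arrangement puts C6 pseudo-equatorial at C5 and therefore gives the ring-trans C4=C5 alkene. The ring-cis (4Z) alkene of the target needs an axial arm or a boat, which is not secured. The C3 configuration depends on the enol ether geometry and on the same transition-state choice. After the expansion, the C14 methyl must be added to the C10 ketone with facial control, C12 must be oxidised to the lactone level, and four ethers must be removed.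
- Comparison: this road is clearly better at ring formation, which is the weakest point of the chosen plan. The chosen plan sets against it an alkene geometry fixed before any ring exists, a C10 that arrives with its methyl group, and the lactone with C13 already in place.

**Alternative 3:** The cut is the C1–C10 bond, leading to keto aldehyde A6, which has a saturated lactone lacking C13 and silyl ethers at C3 and C8. In the forward step low-valent titanium from TiCl3(DME)1.5 and Zn–Cu couple closes diol A5.

- Merits: ring and diol form in one step, and the titanium pinacol has direct precedent for ten-membered diols.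
- Weak points: the assembly of A6 is left open. C8 has to be set in the open chain. C13 must be introduced afterwards by enolate chemistry on a molecule with a free diol. The two identical silyl ethers at C3 and C8 give no handle for a selective angeloylation. The configuration at C1 and C10 is uncontrolled.
- Comparison: the chosen plan closes the ring by the same type of reaction and shares the stereochemical uncertainty. Its SmI2 closure is less well precedented for this ring size than the titanium reagent. It adds a convergent route to the keto aldehyde, C13 in place as a masked methylene, and a dithiane that lets C8 be set after C10 by 1,3-induction and leaves C8–OH as the only acylable hydroxyl.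

Key step: step 10

## Route

Assumption on the chemistry: the (R,R)-enantiomer of ProPhenol is taken to deliver the propiolate to the aldehyde face that gives the S carbinols 3 and 8. In both, the alkynyl carbon outranks the aldehyde residue, so one ligand enantiomer serves twice. A Mosher ester check on 3 decides, and the antipodal ligand is used in steps 1 and 6 if the sense is reversed.

Step 1
Reactants: 1 3-[(tert-butyldimethylsilyl)oxy]propanal; 2 methyl propiolate
Product: 3 methyl (4S)-6-[(tert-butyldimethylsilyl)oxy]-4-hydroxyhex-2-ynoate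
Conditions: (R,R)-ProPhenol (10 mol %), Me2Zn, Ph3PO (20 mol %), toluene, 0 °C, slow addition of 1
Reagents that add atoms: none
Why: Zn–ProPhenol-catalysed enantioselective alkynylation of an aldehyde; the dinuclear zinc complex holds the zinc acetylide and the aldehyde and delivers the alkynyl group to one carbonyl face, which sets C3 (S) under ligand control, and slow addition of 1 limits aldol self-condensation.

Step 2
Reactants: 3 methyl (4S)-6-[(tert-butyldimethylsilyl)oxy]-4-hydroxyhex-2-ynoate
Product: 4 methyl (4S)-6-[(tert-butyldimethylsilyl)oxy]-4-[(tert-butyldiphenylsilyl)oxy]hex-2-ynoate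
Conditions: TBDPSCl, imidazole, DMAP (cat.), CH2Cl2, 0 to 25 °C
Reagents that add atoms: tert-butyl(chloro)diphenylsilane, CC(C)(C)[Si](Cl)(c1ccccc1)c1ccccc1
Why: Standard silylation of a secondary propargylic alcohol; the robust silyl ether blocks lactonisation after step 3 and outlasts the aqueous acid of step 11 that removes the primary silyl ether.

Step 3
Reactants: 4 methyl (4S)-6-[(tert-butyldimethylsilyl)oxy]-4-[(tert-butyldiphenylsilyl)oxy]hex-2-ynoate
Product: 5 methyl (2Z,4S)-6-[(tert-butyldimethylsilyl)oxy]-4-[(tert-butyldiphenylsilyl)oxy]-3-methylhex-2-enoate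
Conditions: MeLi (2 equiv), CuI (1 equiv), THF, −78 °C; MeOH at −78 °C, then aq. NH4Cl
Reagents that add atoms: lithium dimethylcuprate, [Li+].C[Cu-]C
Why: Conjugate addition of a Gilman cuprate to an ynoate is a syn carbocupration; protonation at −78 °C with retention leaves C15 trans to the ester carbon, so C3 and the future C6 are cis across C4=C5, and the low temperature prevents equilibration through the allenoate.

Step 4
Reactants: 5 methyl (2Z,4S)-6-[(tert-butyldimethylsilyl)oxy]-4-[(tert-butyldiphenylsilyl)oxy]-3-methylhex-2-enoate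
Product: 6 (2Z,4S)-6-[(tert-butyldimethylsilyl)oxy]-4-[(tert-butyldiphenylsilyl)oxy]-3-methylhex-2-en-1-ol
Conditions: iBu2AlH (2.2 equiv), CH2Cl2, −78 °C; Rochelle salt work-up
Reagents that add atoms: none
Why: 1,2-Reduction of an α,β-unsaturated ester to the allylic alcohol with iBu2AlH; the alkene geometry and both silyl ethers are untouched.

Step 5
Reactants: 6 (2Z,4S)-6-[(tert-butyldimethylsilyl)oxy]-4-[(tert-butyldiphenylsilyl)oxy]-3-methylhex-2-en-1-ol
Product: 7 (2Z,4S)-6-[(tert-butyldimethylsilyl)oxy]-4-[(tert-butyldiphenylsilyl)oxy]-3-methylhex-2-enal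
Conditions: TEMPO (10 mol %), PhI(OAc)2, CH2Cl2, 25 °C
Reagents that add atoms: none
Why: Oxoammonium (TEMPO) oxidation of an allylic alcohol under neutral conditions, which is known to keep Z allylic alcohols from isomerising on the way to the enal.

Step 6
Reactants: 7 (2Z,4S)-6-[(tert-butyldimethylsilyl)oxy]-4-[(tert-butyldiphenylsilyl)oxy]-3-methylhex-2-enal; 2 methyl propiolate
Product: 8 methyl (4S,5Z,7S)-9-[(tert-butyldimethylsilyl)oxy]-7-[(tert-butyldiphenylsilyl)oxy]-4-hydroxy-6-methylnon-5-en-2-ynoate
Conditions: (R,R)-ProPhenol (20 mol %), Me2Zn, Ph3PO (40 mol %), toluene, 0 °C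
Reagents that add atoms: none
Why: Second Zn–ProPhenol alkynylation, on the substrate class (enals) for which it works best; the ligand sets C6 (4S in 8) and overrides the remote C3 centre, and the mild zinc alkoxide medium should leave the Z enal intact.

Step 7
Reactants: 8 methyl (4S,5Z,7S)-9-[(tert-butyldimethylsilyl)oxy]-7-[(tert-butyldiphenylsilyl)oxy]-4-hydroxy-6-methylnon-5-en-2-ynoate
Product: 10 (5R)-5-{(1Z,3S)-5-[(tert-butyldimethylsilyl)oxy]-3-[(tert-butyldiphenylsilyl)oxy]-2-methylpent-1-en-1-yl}furan-2(5H)-one, via Z-hydroxy enoate 9 (not isolated)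
Conditions: H2 (1 atm), Pd/CaCO3 poisoned with Pb(OAc)2, quinoline, EtOAc, 25 °C; then PPTS (cat.), CH2Cl2, 25 °C
Reagents that add atoms: none
Why: Lindlar semihydrogenation gives the Z γ-hydroxy enoate, which lactonises to the butenolide by intramolecular transesterification; the trisubstituted alkene is inert, C6 is not touched, and its descriptor changes from 4S in 8 to 5R in 10 by priority only.

Step 8
Reactants: 11 4,4-dimethoxybutan-2-one; 12 propane-1,3-dithiol
Product: 13 1-(1,3-dithian-2-yl)propan-2-one
Conditions: BF3·OEt2, CH2Cl2, −20 to 0 °C, 1.0 equiv of 12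
Reagents that add atoms: none
Why: Lewis-acid transthioacetalisation; the dimethyl acetal ionises to an oxocarbenium ion and is captured by the dithiol much faster than the ketone is thioketalised, and the competing path through the β-methoxy enone converges on the same β-keto dithiane.

Step 9
Reactants: 13 1-(1,3-dithian-2-yl)propan-2-one
Product: 14 2-[(2-methyl-1,3-dioxolan-2-yl)methyl]-1,3-dithiane
Conditions: (TMSOCH2)2, TMSOTf (cat.), CH2Cl2, −78 to −20 °C
Reagents that add atoms: 1,2-bis(trimethylsilyloxy)ethane, C[Si](C)(C)OCCO[Si](C)(C)C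
Why: Noyori ketalisation under aprotic conditions masks the ketone without opening the β-keto dithiane, so the C8 hydrogen is the only acidic one in 14.

Step 10
Reactants: 14 2-[(2-methyl-1,3-dioxolan-2-yl)methyl]-1,3-dithiane; 10 (5R)-5-{(1Z,3S)-5-[(tert-butyldimethylsilyl)oxy]-3-[(tert-butyldiphenylsilyl)oxy]-2-methylpent-1-en-1-yl}furan-2(5H)-one; 15 dimethylmethyleneiminium iodide
Product: 18 (3S,4R,5S)-5-{(1Z,3S)-5-[(tert-butyldimethylsilyl)oxy]-3-[(tert-butyldiphenylsilyl)oxy]-2-methylpent-1-en-1-yl}-3-[(dimethylamino)methyl]-4-{2-[(2-methyl-1,3-dioxolan-2-yl)methyl]-1,3-dithian-2-yl}oxolan-2-one, via 2-lithiodithiane 16 (not isolated), via lithium lactone enolate 17 (not isolated)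
Conditions: 14, n-BuLi, THF, −30 °C; HMPA, −78 °C; 10 added slowly, −78 °C; then 15, −78 to 0 °C
Reagents that add atoms: none
Why: n-BuLi removes the C8 hydrogen of 14, and in THF–HMPA the sulfur-stabilised carbanion 16 reacts as a separated ion pair and adds 1,4 to C7 of butenolide 10 to give lithium enolate 17, which is C-alkylated at C11 by iminium salt 15 in a Mannich reaction. The closest known reaction type is the tandem conjugate addition of 2-lithio-1,3-dithianes to butenolides with alkylation of the lactone enolate, as used for trans-disubstituted lignan lactones, joined to the aminomethylation of lactone enolates with this iminium salt. No ring is closed; the C7–C8 and C11–C13 bonds form and all fifteen skeletal carbons are united. C7 is controlled by C6: the alkenyl group shields one face of the planar butenolide, so the bulky nucleophile enters anti and the C6/C7 relationship is trans. C11 is controlled by C7: the enolate is attacked anti to the new quaternary dithianyl group, and since this centre is lost in step 18 its purity only simplifies handling. The step needs 1,4- over 1,2-addition, secured by HMPA and by the soft tertiary dithianyl anion, and addition over deprotonation at C6, favoured by −78 °C and by adding 10 slowly to 16. The descriptor at C6 changes from R in 10 to S in 18 by priority only.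

Step 11
Reactants: 18 (3S,4R,5S)-5-{(1Z,3S)-5-[(tert-butyldimethylsilyl)oxy]-3-[(tert-butyldiphenylsilyl)oxy]-2-methylpent-1-en-1-yl}-3-[(dimethylamino)methyl]-4-{2-[(2-methyl-1,3-dioxolan-2-yl)methyl]-1,3-dithian-2-yl}oxolan-2-one
Product: 19 (3S,4R,5S)-5-{(1Z,3S)-3-[(tert-butyldiphenylsilyl)oxy]-5-hydroxy-2-methylpent-1-en-1-yl}-3-[(dimethylamino)methyl]-4-[2-(2-oxopropyl)-1,3-dithian-2-yl]oxolan-2-one
Conditions: 1 M aq. HCl, THF, 25 °C; NaHCO3 work-up
Reagents that add atoms: water, O
Why: Acid hydrolysis removes the primary tert-butyldimethylsilyl ether and the ketone dioxolane in one operation, while the dithiane, the tert-butyldiphenylsilyl ether and the lactone are stable to dilute acid and the amine is simply protonated.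

Step 12
Reactants: 19 (3S,4R,5S)-5-{(1Z,3S)-3-[(tert-butyldiphenylsilyl)oxy]-5-hydroxy-2-methylpent-1-en-1-yl}-3-[(dimethylamino)methyl]-4-[2-(2-oxopropyl)-1,3-dithian-2-yl]oxolan-2-one
Product: 20 (3S,4R,5S)-5-{(1Z,3S)-3-[(tert-butyldiphenylsilyl)oxy]-2-methyl-5-oxopent-1-en-1-yl}-3-[(dimethylamino)methyl]-4-[2-(2-oxopropyl)-1,3-dithian-2-yl]oxolan-2-one
Conditions: (COCl)2, DMSO, CH2Cl2, −78 °C; Et3N, −78 to −20 °C
Reagents that add atoms: none
Why: Swern oxidation of the primary alcohol to the C1 aldehyde; activated DMSO tolerates the dithiane and the tertiary amine, and the cold basic work-up limits β-elimination of the C3 silyloxy group.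

Step 13
Reactants: 20 (3S,4R,5S)-5-{(1Z,3S)-3-[(tert-butyldiphenylsilyl)oxy]-2-methyl-5-oxopent-1-en-1-yl}-3-[(dimethylamino)methyl]-4-[2-(2-oxopropyl)-1,3-dithian-2-yl]oxolan-2-one
Product: 21 (1S,3S,4Z,6S,7R,10R,11S)-3-[(tert-butyldiphenylsilyl)oxy]-13-(dimethylamino)-1,10-dihydroxy-8,8-(propane-1,3-diyldisulfanediyl)germacr-4-en-12,6-olide
Conditions: SmI2 (4 equiv), THF, 25 °C, slow addition of 20 to 0.002 M
Reagents that add atoms: none
Why: Intramolecular pinacol coupling of a keto aldehyde: the C1 ketyl adds to the C10 ketone and closes the ten-membered ring, helped by the quaternary dithiane carbon, the Z alkene and the lactone, which turn the chain; SmI2 is chosen because it spares thioacetals, lactones and amines. C1 and C10 are set by the conformation of the closing ring with both oxygens held on samarium; this control is not secured in advance (see the fallback).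

Step 14
Reactants: 21 (1S,3S,4Z,6S,7R,10R,11S)-3-[(tert-butyldiphenylsilyl)oxy]-13-(dimethylamino)-1,10-dihydroxy-8,8-(propane-1,3-diyldisulfanediyl)germacr-4-en-12,6-olide
Product: 22 (1S,3S,4Z,6S,7R,10R,11S)-3-[(tert-butyldiphenylsilyl)oxy]-13-(dimethylamino)-10-hydroxy-8,8-(propane-1,3-diyldisulfanediyl)-1-[(triethylsilyl)oxy]germacr-4-en-12,6-olide
Conditions: TESCl, imidazole, DMF, 0 °C
Reagents that add atoms: chlorotriethylsilane, CC[Si](Cl)(CC)CC
Why: Silylation with a silyl chloride and imidazole takes the secondary C1 hydroxyl and leaves the tertiary C10 hydroxyl free, which is needed as the directing group in step 16.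

Step 15
Reactants: 22 (1S,3S,4Z,6S,7R,10R,11S)-3-[(tert-butyldiphenylsilyl)oxy]-13-(dimethylamino)-10-hydroxy-8,8-(propane-1,3-diyldisulfanediyl)-1-[(triethylsilyl)oxy]germacr-4-en-12,6-olide
Product: 23 (1S,3S,4Z,6S,7R,10R,11S)-3-[(tert-butyldiphenylsilyl)oxy]-13-(dimethylamino)-10-hydroxy-8-oxo-1-[(triethylsilyl)oxy]germacr-4-en-12,6-olide
Conditions: Hg(ClO4)2, CaCO3, THF/H2O (5:1), 0 °C; used at once
Reagents that add atoms: water, O
Why: Divalent mercury-assisted hydrolysis of the dithiane is fast at 0 °C and the CaCO3 buffer keeps the medium near neutral, which protects the silyl ethers; the β-hydroxy ketone is not stored, because base could epimerise C7 or expel the C6 carboxylate.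

Step 16
Reactants: 23 (1S,3S,4Z,6S,7R,10R,11S)-3-[(tert-butyldiphenylsilyl)oxy]-13-(dimethylamino)-10-hydroxy-8-oxo-1-[(triethylsilyl)oxy]germacr-4-en-12,6-olide
Product: 24 (1S,3S,4Z,6S,7S,8R,10R,11S)-3-[(tert-butyldiphenylsilyl)oxy]-13-(dimethylamino)-8,10-dihydroxy-1-[(triethylsilyl)oxy]germacr-4-en-12,6-olide
Conditions: Me4NBH(OAc)3, MeCN/AcOH (1:1), −30 °C
Reagents that add atoms: none
Why: Evans–Saksena reduction: the C10 hydroxyl exchanges onto boron and delivers hydride to C8 through a chair six-membered transition state with the larger C10 substituent (C1) equatorial, giving the 8,10-anti diol, which is 8R; the acidic medium keeps the amine protonated and the C7 hydrogen in place.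

Step 17
Reactants: 24 (1S,3S,4Z,6S,7S,8R,10R,11S)-3-[(tert-butyldiphenylsilyl)oxy]-13-(dimethylamino)-8,10-dihydroxy-1-[(triethylsilyl)oxy]germacr-4-en-12,6-olide; 25 angelic acid
Product: 27 (1S,3S,4Z,6S,7S,8R,10R,11S)-3-[(tert-butyldiphenylsilyl)oxy]-13-(dimethylamino)-10-hydroxy-8-{[(2Z)-2-methylbut-2-enoyl]oxy}-1-[(triethylsilyl)oxy]germacr-4-en-12,6-olide, via mixed anhydride 26 (not isolated)
Conditions: 25, 2,4,6-Cl3C6H2COCl, Et3N, toluene, 25 °C; then 24, 60 °C
Reagents that add atoms: none
Why: Yamaguchi esterification through the mixed anhydride of angelic acid, the established way to make angelates with little isomerisation to the tiglate; only the secondary C8 hydroxyl is acylated because the C10 hydroxyl is tertiary.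

Step 18
Reactants: 27 (1S,3S,4Z,6S,7S,8R,10R,11S)-3-[(tert-butyldiphenylsilyl)oxy]-13-(dimethylamino)-10-hydroxy-8-{[(2Z)-2-methylbut-2-enoyl]oxy}-1-[(triethylsilyl)oxy]germacr-4-en-12,6-olide
Product: 29 (1S,3S,4Z,6S,7S,8R,10R)-3-[(tert-butyldiphenylsilyl)oxy]-10-hydroxy-8-{[(2Z)-2-methylbut-2-enoyl]oxy}-1-[(triethylsilyl)oxy]germacra-4,11(13)-dien-12,6-olide, via trimethylammonium iodide 28 (not isolated)
Conditions: MeI (excess), THF, 25 °C; then aq. NaHCO3, CH2Cl2, 25 °C
Reagents that add atoms: none
Why: Quaternisation of the Mannich base and E1cB loss of trimethylamine under bicarbonate is the standard release of an α-methylene lactone from its amine adduct; the conditions are too mild to isomerise the angelate.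

Step 19
Reactants: 29 (1S,3S,4Z,6S,7S,8R,10R)-3-[(tert-butyldiphenylsilyl)oxy]-10-hydroxy-8-{[(2Z)-2-methylbut-2-enoyl]oxy}-1-[(triethylsilyl)oxy]germacra-4,11(13)-dien-12,6-olide
Product: 30 (1S,3S,4Z,6S,7S,8R,10R)-1,3,10-trihydroxy-8-{[(2Z)-2-methylbut-2-enoyl]oxy}germacra-4,11(13)-dien-12,6-olide (CNP0249520.1)
Conditions: TBAF, AcOH (1:1), THF, 0 to 25 °C
Reagents that add atoms: none
Why: Fluoride desilylation buffered with acetic acid removes both silyl ethers without generating free alkoxide, so the methylene lactone is not attacked and the angelate neither migrates nor isomerises.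

## Compound list

1 | 3-[(tert-butyldimethylsilyl)oxy]propanal | O=CCCO[Si](C)(C)C(C)(C)C | starting material
2 | methyl propiolate | C#CC(=O)OC | starting material
3 | methyl (4S)-6-[(tert-butyldimethylsilyl)oxy]-4-hydroxyhex-2-ynoate | COC(=O)C#C[C@@H](O)CCO[Si](C)(C)C(C)(C)C | intermediate
4 | methyl (4S)-6-[(tert-butyldimethylsilyl)oxy]-4-[(tert-butyldiphenylsilyl)oxy]hex-2-ynoate | COC(=O)C#C[C@@H](O[Si](c1ccccc1)(c1ccccc1)C(C)(C)C)CCO[Si](C)(C)C(C)(C)C | intermediate
5 | methyl (2Z,4S)-6-[(tert-butyldimethylsilyl)oxy]-4-[(tert-butyldiphenylsilyl)oxy]-3-methylhex-2-enoate | COC(=O)/C=C(/C)[C@@H](O[Si](c1ccccc1)(c1ccccc1)C(C)(C)C)CCO[Si](C)(C)C(C)(C)C | intermediate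
6 | (2Z,4S)-6-[(tert-butyldimethylsilyl)oxy]-4-[(tert-butyldiphenylsilyl)oxy]-3-methylhex-2-en-1-ol | OC/C=C(/C)[C@@H](O[Si](c1ccccc1)(c1ccccc1)C(C)(C)C)CCO[Si](C)(C)C(C)(C)C | intermediate
7 | (2Z,4S)-6-[(tert-butyldimethylsilyl)oxy]-4-[(tert-butyldiphenylsilyl)oxy]-3-methylhex-2-enal | O=C/C=C(/C)[C@@H](O[Si](c1ccccc1)(c1ccccc1)C(C)(C)C)CCO[Si](C)(C)C(C)(C)C | intermediate
8 | methyl (4S,5Z,7S)-9-[(tert-butyldimethylsilyl)oxy]-7-[(tert-butyldiphenylsilyl)oxy]-4-hydroxy-6-methylnon-5-en-2-ynoate | COC(=O)C#C[C@@H](O)/C=C(/C)[C@@H](O[Si](c1ccccc1)(c1ccccc1)C(C)(C)C)CCO[Si](C)(C)C(C)(C)C | intermediate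
9 | methyl (2Z,4R,5Z,7S)-9-[(tert-butyldimethylsilyl)oxy]-7-[(tert-butyldiphenylsilyl)oxy]-4-hydroxy-6-methylnona-2,5-dienoate (not isolated) | COC(=O)/C=C\[C@@H](O)/C=C(/C)[C@@H](O[Si](c1ccccc1)(c1ccccc1)C(C)(C)C)CCO[Si](C)(C)C(C)(C)C | intermediate
10 | (5R)-5-{(1Z,3S)-5-[(tert-butyldimethylsilyl)oxy]-3-[(tert-butyldiphenylsilyl)oxy]-2-methylpent-1-en-1-yl}furan-2(5H)-one | O=C1C=C[C@H](/C=C(/C)[C@@H](O[Si](c2ccccc2)(c2ccccc2)C(C)(C)C)CCO[Si](C)(C)C(C)(C)C)O1 | intermediate
11 | 4,4-dimethoxybutan-2-one | CC(=O)CC(OC)OC | starting material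
12 | propane-1,3-dithiol | SCCCS | starting material
13 | 1-(1,3-dithian-2-yl)propan-2-one | CC(=O)CC1SCCCS1 | intermediate
14 | 2-[(2-methyl-1,3-dioxolan-2-yl)methyl]-1,3-dithiane | CC1(CC2SCCCS2)OCCO1 | intermediate
15 | dimethylmethyleneiminium iodide | C=[N+](C)C.[I-] | starting material
16 | 2-lithio-2-[(2-methyl-1,3-dioxolan-2-yl)methyl]-1,3-dithiane (not isolated) | [Li]C1(CC2(C)OCCO2)SCCCS1 | intermediate
17 | lithium enolate of the C7 conjugate adduct, C12(OLi)=C11 (not isolated) | [Li]OC1=C[C@@H](C2(CC3(C)OCCO3)SCCCS2)[C@H](/C=C(/C)[C@@H](O[Si](c2ccccc2)(c2ccccc2)C(C)(C)C)CCO[Si](C)(C)C(C)(C)C)O1 | intermediate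
18 | (3S,4R,5S)-5-{(1Z,3S)-5-[(tert-butyldimethylsilyl)oxy]-3-[(tert-butyldiphenylsilyl)oxy]-2-methylpent-1-en-1-yl}-3-[(dimethylamino)methyl]-4-{2-[(2-methyl-1,3-dioxolan-2-yl)methyl]-1,3-dithian-2-yl}oxolan-2-one | O=C1[C@H](CN(C)C)[C@@H](C2(CC3(C)OCCO3)SCCCS2)[C@H](/C=C(/C)[C@@H](O[Si](c2ccccc2)(c2ccccc2)C(C)(C)C)CCO[Si](C)(C)C(C)(C)C)O1 | intermediate
19 | (3S,4R,5S)-5-{(1Z,3S)-3-[(tert-butyldiphenylsilyl)oxy]-5-hydroxy-2-methylpent-1-en-1-yl}-3-[(dimethylamino)methyl]-4-[2-(2-oxopropyl)-1,3-dithian-2-yl]oxolan-2-one | O=C1[C@H](CN(C)C)[C@@H](C2(CC(C)=O)SCCCS2)[C@H](/C=C(/C)[C@@H](O[Si](c2ccccc2)(c2ccccc2)C(C)(C)C)CCO)O1 | intermediate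
20 | (3S,4R,5S)-5-{(1Z,3S)-3-[(tert-butyldiphenylsilyl)oxy]-2-methyl-5-oxopent-1-en-1-yl}-3-[(dimethylamino)methyl]-4-[2-(2-oxopropyl)-1,3-dithian-2-yl]oxolan-2-one | O=C1[C@H](CN(C)C)[C@@H](C2(CC(C)=O)SCCCS2)[C@H](/C=C(/C)[C@@H](O[Si](c2ccccc2)(c2ccccc2)C(C)(C)C)CC=O)O1 | intermediate
21 | (1S,3S,4Z,6S,7R,10R,11S)-3-[(tert-butyldiphenylsilyl)oxy]-13-(dimethylamino)-1,10-dihydroxy-8,8-(propane-1,3-diyldisulfanediyl)germacr-4-en-12,6-olide | CN(C)C[C@H]1C(=O)O[C@H]2/C=C(/C)[C@@H](O[Si](c3ccccc3)(c3ccccc3)C(C)(C)C)C[C@H](O)[C@](C)(O)CC3(SCCCS3)[C@H]12 | intermediate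
22 | (1S,3S,4Z,6S,7R,10R,11S)-3-[(tert-butyldiphenylsilyl)oxy]-13-(dimethylamino)-10-hydroxy-8,8-(propane-1,3-diyldisulfanediyl)-1-[(triethylsilyl)oxy]germacr-4-en-12,6-olide | CN(C)C[C@H]1C(=O)O[C@H]2/C=C(/C)[C@@H](O[Si](c3ccccc3)(c3ccccc3)C(C)(C)C)C[C@H](O[Si](CC)(CC)CC)[C@](C)(O)CC3(SCCCS3)[C@H]12 | intermediate
23 | (1S,3S,4Z,6S,7R,10R,11S)-3-[(tert-butyldiphenylsilyl)oxy]-13-(dimethylamino)-10-hydroxy-8-oxo-1-[(triethylsilyl)oxy]germacr-4-en-12,6-olide | CN(C)C[C@H]1C(=O)O[C@H]2/C=C(/C)[C@@H](O[Si](c3ccccc3)(c3ccccc3)C(C)(C)C)C[C@H](O[Si](CC)(CC)CC)[C@](C)(O)CC(=O)[C@H]12 | intermediate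
24 | (1S,3S,4Z,6S,7S,8R,10R,11S)-3-[(tert-butyldiphenylsilyl)oxy]-13-(dimethylamino)-8,10-dihydroxy-1-[(triethylsilyl)oxy]germacr-4-en-12,6-olide | CN(C)C[C@H]1C(=O)O[C@H]2/C=C(/C)[C@@H](O[Si](c3ccccc3)(c3ccccc3)C(C)(C)C)C[C@H](O[Si](CC)(CC)CC)[C@](C)(O)C[C@@H](O)[C@H]12 | intermediate
25 | angelic acid, (2Z)-2-methylbut-2-enoic acid | C/C=C(/C)C(=O)O | starting material
26 | (2Z)-2-methylbut-2-enoic 2,4,6-trichlorobenzoic anhydride (not isolated) | C/C=C(/C)C(=O)OC(=O)c1c(Cl)cc(Cl)cc1Cl | intermediate
27 | (1S,3S,4Z,6S,7S,8R,10R,11S)-3-[(tert-butyldiphenylsilyl)oxy]-13-(dimethylamino)-10-hydroxy-8-{[(2Z)-2-methylbut-2-enoyl]oxy}-1-[(triethylsilyl)oxy]germacr-4-en-12,6-olide | CN(C)C[C@H]1C(=O)O[C@H]2/C=C(/C)[C@@H](O[Si](c3ccccc3)(c3ccccc3)C(C)(C)C)C[C@H](O[Si](CC)(CC)CC)[C@](C)(O)C[C@@H](OC(=O)/C(C)=C\C)[C@H]12 | intermediate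
28 | C13 trimethylammonium iodide of 27 (not isolated) | C[N+](C)(C)C[C@H]1C(=O)O[C@H]2/C=C(/C)[C@@H](O[Si](c3ccccc3)(c3ccccc3)C(C)(C)C)C[C@H](O[Si](CC)(CC)CC)[C@](C)(O)C[C@@H](OC(=O)/C(C)=C\C)[C@H]12.[I-] | intermediate
29 | (1S,3S,4Z,6S,7S,8R,10R)-3-[(tert-butyldiphenylsilyl)oxy]-10-hydroxy-8-{[(2Z)-2-methylbut-2-enoyl]oxy}-1-[(triethylsilyl)oxy]germacra-4,11(13)-dien-12,6-olide | C=C1C(=O)O[C@H]2/C=C(/C)[C@@H](O[Si](c3ccccc3)(c3ccccc3)C(C)(C)C)C[C@H](O[Si](CC)(CC)CC)[C@](C)(O)C[C@@H](OC(=O)/C(C)=C\C)[C@H]12 | intermediate
30 | (1S,3S,4Z,6S,7S,8R,10R)-1,3,10-trihydroxy-8-{[(2Z)-2-methylbut-2-enoyl]oxy}germacra-4,11(13)-dien-12,6-olide (CNP0249520.1) | C=C1C(=O)O[C@H]2/C=C(/C)[C@@H](O)C[C@H](O)[C@](C)(O)C[C@@H](OC(=O)/C(C)=C\C)[C@H]12 | target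

## Step count and risk

Total step count: 19. Longest linear sequence: 17 steps (steps 1–7 and 10–19, from aldehyde 1). The dithiane branch (steps 8 and 9) joins at step 10.

**Step 10 (key step).** The most likely failure is deprotonation at C6 in competition with conjugate addition. The C6 hydrogen is allylic to C4=C5 and vinylogously α to the lactone carbonyl, so a strongly basic carbanion can form the 2-oxidofuran. That erases the C6 configuration and consumes the nucleophile. 1,2-Addition is the second risk.

The fallback sets out from 14 and 10 and comes back at 18. Dithiane 14 is lithiated and carboxylated with CO2 to 2-[(2-methyl-1,3-dioxolan-2-yl)methyl]-1,3-dithiane-2-carboxylic acid F1. Visible-light photoredox decarboxylation of F1 ([Ir{dF(CF3)ppy}2(dtbbpy)]PF6, K2HPO4, DMSO, blue light) generates the neutral 2-dithianyl radical. It adds to C7 of 10 anti to the C6 substituent in a Giese reaction, with no base able to touch the C6 hydrogen, and gives the (4R,5S)-4-dithianyl-5-alkenyl lactone F2. F2 is then deprotonated at C11 with LiN(iPr)2 at −78 °C and aminomethylated with 15 anti to the C7 substituent to give 18.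

**Step 13.** The closure may give poor control of the relative configuration at C1 and C10, and of their sense relative to C7, because nothing but the conformation of the closing ring decides it. Intermolecular coupling and simple reduction of the aldehyde compete at insufficient dilution.

The fallback sets out from 20 and comes back at 21. It corrects C1 by substrate control. If the closure delivers the trans diol, the (1R,10R)-1-epi diol F3, its secondary hydroxyl is oxidised under Swern conditions to the C1-oxo C10-hydroxy ketol F4. F4 is reduced with Zn(BH4)2 in Et2O at −20 °C. In the five-membered zinc chelate hydride enters from the side of the C14 methyl group, which places the C1 and C10 oxygens in the erythro relationship of 21. A wrong configuration at C10 cannot be repaired this way and would call for another closing reagent.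

**Step 6.** The Z enal may isomerise to the E enal under the Lewis-acidic zinc medium, and the ligand may be mismatched with the C3 centre, so that facial selectivity at C6 is low.

The fallback sets out from 7 and comes back at 8. Lithium methyl propiolate (from 2 and LiN(SiMe3)2, THF, −78 °C) is added without control to give 8 together with its (4R)-epimer F5. The mixture is oxidised with MnO2 to methyl (5Z,7S)-9-[(tert-butyldimethylsilyl)oxy]-7-[(tert-butyldiphenylsilyl)oxy]-6-methyl-4-oxonon-5-en-2-ynoate F6. F6 is reduced with (S)-Alpine-Borane (Midland reduction of a γ-oxo ynoate), for which the alkynyl group is the small substituent, to give 8.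

**Step 17.** The angelate may isomerise to the tiglate in the activated acyl species. Acylation of the hindered C8 hydroxyl may be slow. Warm triethylamine may promote acyl migration of the lactone from O6 to O8.

The fallback sets out from 24 and comes back at 27. It builds the Z alkene on the molecule. The C8 hydroxyl is esterified with 2-[bis(2,2,2-trifluoroethoxy)phosphoryl]propanoic acid (carbodiimide, DMAP, 0 °C) to the C8 phosphonopropionate F7. Still–Gennari olefination of F7 with acetaldehyde (KN(SiMe3)2, 18-crown-6, THF, −78 °C) gives the Z-configured 2-methylbut-2-enoate 27 under kinetic control.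

## Further compounds

F1 | step 10 | 2-[(2-methyl-1,3-dioxolan-2-yl)methyl]-1,3-dithiane-2-carboxylic acid | CC1(CC2(C(=O)O)SCCCS2)OCCO1
F2 | step 10 | (4R,5S)-5-{(1Z,3S)-5-[(tert-butyldimethylsilyl)oxy]-3-[(tert-butyldiphenylsilyl)oxy]-2-methylpent-1-en-1-yl}-4-{2-[(2-methyl-1,3-dioxolan-2-yl)methyl]-1,3-dithian-2-yl}oxolan-2-one | O=C1C[C@@H](C2(CC3(C)OCCO3)SCCCS2)[C@H](/C=C(/C)[C@@H](O[Si](c2ccccc2)(c2ccccc2)C(C)(C)C)CCO[Si](C)(C)C(C)(C)C)O1
F3 | step 13 | (1R,3S,4Z,6S,7R,10R,11S)-1-epimer of diol 21 | CN(C)C[C@H]1C(=O)O[C@H]2/C=C(/C)[C@@H](O[Si](c3ccccc3)(c3ccccc3)C(C)(C)C)C[C@@H](O)[C@](C)(O)CC3(SCCCS3)[C@H]12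
F4 | step 13 | (3S,4Z,6S,7R,10R,11S)-3-[(tert-butyldiphenylsilyl)oxy]-13-(dimethylamino)-10-hydroxy-1-oxo-8,8-(propane-1,3-diyldisulfanediyl)germacr-4-en-12,6-olide | CN(C)C[C@H]1C(=O)O[C@H]2/C=C(/C)[C@@H](O[Si](c3ccccc3)(c3ccccc3)C(C)(C)C)CC(=O)[C@](C)(O)CC3(SCCCS3)[C@H]12
F5 | step 6 | methyl (4R,5Z,7S)-9-[(tert-butyldimethylsilyl)oxy]-7-[(tert-butyldiphenylsilyl)oxy]-4-hydroxy-6-methylnon-5-en-2-ynoate | COC(=O)C#C[C@H](O)/C=C(/C)[C@@H](O[Si](c1ccccc1)(c1ccccc1)C(C)(C)C)CCO[Si](C)(C)C(C)(C)C
F6 | step 6 | methyl (5Z,7S)-9-[(tert-butyldimethylsilyl)oxy]-7-[(tert-butyldiphenylsilyl)oxy]-6-methyl-4-oxonon-5-en-2-ynoate | COC(=O)C#CC(=O)/C=C(/C)[C@@H](O[Si](c1ccccc1)(c1ccccc1)C(C)(C)C)CCO[Si](C)(C)C(C)(C)C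
F7 | step 17 | C8 2-[bis(2,2,2-trifluoroethoxy)phosphoryl]propanoate of 24 (both epimers at the phosphonate carbon) | CN(C)C[C@H]1C(=O)O[C@H]2/C=C(/C)[C@@H](O[Si](c3ccccc3)(c3ccccc3)C(C)(C)C)C[C@H](O[Si](CC)(CC)CC)[C@](C)(O)C[C@@H](OC(=O)C(C)P(=O)(OCC(F)(F)F)OCC(F)(F)F)[C@H]12
A1 | alternative 1 | C3–C6 endoperoxide of the ten-membered ring with C7 methyl acrylate, C1/C10 acetonide and C8 angelate | C=C(C(=O)OC)[C@@H]1[C@H]2OO[C@@H](C[C@@H]3OC(C)(C)O[C@]3(C)C[C@H]1OC(=O)/C(C)=C\C)C(C)=C2
A2 | alternative 1 | ten-membered ring diene with cis C3=C4 and cis C5=C6, C7 methyl acrylate, C1/C10 acetonide and C8 angelate | C=C(C(=O)OC)[C@@H]1/C=C\C(C)=C/C[C@@H]2OC(C)(C)O[C@]2(C)C[C@H]1OC(=O)/C(C)=C\C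
A3 | alternative 2 | (4Z)-cyclodecenone with C10 ketone, C3 and C8 methoxymethyl ethers, C6 p-methoxybenzyl ether | C=C(COCc3ccc(OC)cc3)[C@@H]1[C@@H](OCc4ccc(OC)cc4)/C=C(/C)[C@@H](OCOC)CCC(=O)C[C@H]1OCOC
A4 | alternative 2 | all-equatorial cyclohexanol (ring C5–C10) with vinyl and hydroxyl on C10 and an (E)-2-(methoxymethoxy)-1-methylvinyl group on C5 | C=C(COCc3ccc(OC)cc3)[C@@H]1[C@@H](OCc4ccc(OC)cc4)[C@H](/C(C)=C/OCOC)[C@@](O)(C=C)C[C@H]1OCOC
A5 | alternative 3 | ten-membered 1,10-diol with saturated lactone and silyl ethers at C3 and C8 | C1C(=O)O[C@H]2/C=C(/C)[C@@H](O[Si](C)(C)C(C)(C)C)C[C@H](O)[C@](C)(O)C[C@@H](O[Si](C)(C)C(C)(C)C)[C@H]12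
A6 | alternative 3 | open-chain keto aldehyde (C1 aldehyde, C10 methyl ketone) on the saturated lactone | O=C1C[C@@H]([C@H](O[Si](C)(C)C(C)(C)C)CC(C)=O)[C@H](/C=C(/C)[C@@H](O[Si](C)(C)C(C)(C)C)CC=O)O1
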